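**Assumptions**
- The target is the trans-1,2-disubstituted (1S,2R) dihydronaphthalene (C1 carries the aryl group, C2 carries CH2OH), as read from the SMILES.
- Both phenols are carried as allyl ethers, because hydrogenolysis or DDQ would damage the dihydronaphthalene and enal.
- The Friedel–Crafts ring closure occurs on the vanillin-derived ring at the position para to OMe, as in natural aryltetralin biosynthesis.

**Retrosynthesis**
1. Target ← Pd-catalysed double deallylation of the diallyl ether enal **11**.
2. **11** ← chemoselective MnO2 oxidation of the allylic alcohol of diol **10**.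
3. **10** ← global reduction of **9**, which also removes the auxiliary.
4. **9** (the only ring formed, with C1 set trans to C2) ← intramolecular cationic Friedel–Crafts cyclisation of the Evans syn-aldol adduct **8**.
5. **8** ← Evans aldol of imide **7** with aldehyde **3**; **7** ← Stobbe half-ester **5**, from **3** and dimethyl succinate. Both aryl rings come from vanillin.

**Route**

**Step 1**
Reactants: 1 vanillin; 2 allyl bromide
Product: 3 4-(allyloxy)-3-methoxybenzaldehyde
Conditions: K2CO3, DMF, rt
Reagents that add atoms: allyl bromide, C=CCBr (also reactant 2)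
Why: Williamson O-allylation gives a phenol protecting group that survives base, Lewis acid and hydride, and is later removed under neutral Pd(0) conditions.

**Step 2**
Reactants: 3; 4 dimethyl succinate
Product: 5 (E)-4-[4-(allyloxy)-3-methoxyphenyl]-3-(methoxycarbonyl)but-3-enoic acid
Conditions: KOtBu, tBuOH, reflux; then aq. HCl
Reagents that add atoms: none (dimethyl succinate is reactant 4)
Why: The Stobbe condensation (aldol, lactonisation, E1cB ring opening) gives the half-ester with the aryl group cis to CH2CO2H, which is the cis ring alkene geometry needed for C3=C4.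

**Step 3**
Reactants: 5; 6 (S)-4-benzyloxazolidin-2-one
Product: 7 imide (acyl = Stobbe acid)
Conditions: PivCl, Et3N, THF, –20 °C; then lithium salt of 6 (n-BuLi, THF, –78 °C)
Reagents that add atoms: none (the pivaloyl group is lost)
Why: Mixed-anhydride N-acylation attaches the chiral auxiliary that will control C2 in the next step.

**Step 4**
Reactants: 7; 3
Product: 8 Evans syn-aldol adduct, with (2S) at the imide α-carbon and (S) at the carbinol
Conditions: Bu2BOTf, iPr2NEt, CH2Cl2, 0 °C; then 3 at –78 → 0 °C; then H2O2, MeOH/pH 7 buffer
Reagents that add atoms: none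
Why: The (Z)-boron enolate reacts through a Zimmerman–Traxler transition state (Evans syn aldol), and the (S)-benzyl auxiliary fixes the α-stereocentre, which becomes C2; the carbinol centre is destroyed in Step 5.

**Step 5**
Reactants: 8
Product: 9 dihydronaphthalene imide-ester, (1S,2R)
Conditions: BF3·OEt2, CH2Cl2, –30 → 0 °C
Reagents that add atoms: none (loss of H2O)
Why: Ionisation gives the p-alkoxy diarylmethyl cation, which alkylates the other arene para to OMe in an intramolecular Friedel–Crafts 6-ring closure; the aryl group ends up trans to the C2 substituent, so C1 is set relative to the untouched C2.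

**Step 6**
Reactants: 9
Product: 10 (1S,2R)-diol (2,3-bis(hydroxymethyl)-1,2-dihydronaphthalene, diallyl ether)
Conditions: DIBAL-H (7 equiv), CH2Cl2, –78 → 0 °C
Reagents that add atoms: none (the auxiliary 6 is recovered)
Why: Excess DIBAL-H reduces the acyl oxazolidinone and the conjugated methyl ester to primary alcohols, leaving the allyl ethers and the ring alkene intact; the conditions are non-basic, so C2 does not epimerise.

**Step 7**
Reactants: 10
Product: 11 enal, with the C3 CH2OH oxidised to CHO and the C2 CH2OH retained
Conditions: activated MnO2, CH2Cl2, rt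
Reagents that add atoms: none
Why: MnO2 oxidises only the allylic (cinnamyl-type) alcohol, so the saturated primary alcohol at C2 survives and no stereocentre is touched.

**Step 8**
Reactants: 11
Product: 12 target, (1S,2R)-7-hydroxy-1-(4-hydroxy-3-methoxyphenyl)-2-(hydroxymethyl)-6-methoxy-1,2-dihydronaphthalene-3-carbaldehyde
Conditions: Pd(PPh3)4 (5 mol%), K2CO3, MeOH, rt
Reagents that add atoms: none (the allyl groups are removed)
Why: Tsuji–Trost-type π-allyl deallylation under mild basic conditions frees both phenols without reducing the enal or the ring alkene.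

**Compound list**

| No. | Name | SMILES | Role |
|---|---|---|---|
| 1 | vanillin | COc1cc(C=O)ccc1O | starting material |
| 2 | allyl bromide | C=CCBr | starting material |
| 3 | 4-(allyloxy)-3-methoxybenzaldehyde | C=CCOc1ccc(C=O)cc1OC | intermediate |
| 4 | dimethyl succinate | COC(=O)CCC(=O)OC | starting material |
| 5 | (E)-4-[4-(allyloxy)-3-methoxyphenyl]-3-(methoxycarbonyl)but-3-enoic acid | COC(=O)/C(CC(=O)O)=C/c1ccc(OCC=C)c(OC)c1 | intermediate |
| 6 | (S)-4-benzyloxazolidin-2-one | O=C1N[C@@H](Cc2ccccc2)CO1 | starting material |
| 7 | imide of 5 with 6 | COC(=O)/C(CC(=O)N1[C@@H](Cc2ccccc2)COC1=O)=C/c1ccc(OCC=C)c(OC)c1 | intermediate |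
| 8 | Evans syn-aldol adduct (2S,3S) | O=C(N1[C@@H](Cc2ccccc2)COC1=O)[C@@H](/C(C(=O)OC)=C\c1ccc(OCC=C)c(OC)c1)[C@H](O)c1ccc(OCC=C)c(OC)c1 | intermediate |
| 9 | methyl (1S,2R)-2-{[(4S)-4-benzyl-2-oxooxazolidin-3-yl]carbonyl}-7-allyloxy-1-(4-allyloxy-3-methoxyphenyl)-6-methoxy-1,2-dihydronaphthalene-3-carboxylate | COc1cc([C@H]2c3cc(OCC=C)c(OC)cc3C=C(C(=O)OC)[C@@H]2C(=O)N2[C@@H](Cc3ccccc3)COC2=O)ccc1OCC=C | intermediate |
| 10 | (1S,2R)-[7-allyloxy-1-(4-allyloxy-3-methoxyphenyl)-6-methoxy-1,2-dihydronaphthalene-2,3-diyl]dimethanol | COc1cc([C@H]2c3cc(OCC=C)c(OC)cc3C=C(CO)[C@@H]2CO)ccc1OCC=C | intermediate |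
| 11 | (1S,2R)-7-allyloxy-1-(4-allyloxy-3-methoxyphenyl)-2-(hydroxymethyl)-6-methoxy-1,2-dihydronaphthalene-3-carbaldehyde | COc1cc([C@H]2c3cc(OCC=C)c(OC)cc3C=C(C=O)[C@@H]2CO)ccc1OCC=C | intermediate |
| 12 | (1S,2R)-7-hydroxy-1-(4-hydroxy-3-methoxyphenyl)-2-(hydroxymethyl)-6-methoxy-1,2-dihydronaphthalene-3-carbaldehyde | COc1cc([C@H]2c3cc(O)c(OC)cc3C=C(C=O)[C@@H]2CO)ccc1O | target |

**Totals:** 8 steps, and the longest linear sequence is also 8 steps (1 → 3 → 5 → 7 → 8 → 9 → 10 → 11 → 12).

**Three steps most likely to fail**
1. **Step 5 (Friedel–Crafts cyclisation).** The cation can eliminate to the conjugated diene, the enoate-substituted arene is deactivated, and the trans selectivity is not guaranteed.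
   - Fallback: change the ring-forming disconnection. Make C1 by Rh/chiral-diene 1,4-arylation with the aryl boronic acid of a vanillin-derived arylidene acceptor, then close the ring by intramolecular aldol condensation (C3=C4) of an o-formylaryl aldehyde.
2. **Step 4 (aldol; Step 3 acylation feeds it).** The vinylogous imide enolate may give poor diastereoselectivity, and the β,γ-unsaturated acid may isomerise during acylation.
   - Fallback: drop the auxiliary and run a racemic Stobbe-dianion aldol and cyclisation, then resolve diol **10** by lipase kinetic resolution or chiral preparative HPLC.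
3. **Step 7 (MnO2).** Over-oxidation or aromatisation of the 1-aryl-1,2-dihydronaphthalene to the naphthalene, or an incomplete reaction, could occur.
   - Fallback: reduce imide **9** with LiBH4 to the fused γ-lactone, then partially reduce it with DIBAL-H to the lactol (ring-chain tautomer of the hydroxy-enal), and deallylate, avoiding the oxidation step.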